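## Retrosynthetic overview

1. The target comes from triol 23 by acetylation of the equatorial 7β‑OH only; the diene comes from the (E)‑enal 21 by Wittig methylenation.
2. The key C12–C13 bond is made by a directed aldol condensation of the bicyclic C12 aldehyde 15 with metallated propanal imine 18.
3. The 6β‑OH comes from α‑face hydride reduction of 6‑ketone 12; the 6α‑OH/7β‑OTBS pair comes from hydroboration of silyl enol ether 9 of ketol 8.
4. Ketol 8 comes from exocyclic alkene 4 (allylic hydroxylation, OH‑directed epoxidation, hydride opening, oxidation); 4 comes from the sclareolide‑derived diol by dehydration.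
5. No ring is built: both carbocycles, with C5, C9 and C10, come from (+)‑sclareolide (lactone opened in step 1; only a transient oxirane in steps 5–6).

Assumption: (+)‑sclareolide counts as a cheap bulk chemical; labdane numbering is used, every decalin compound keeps 5α‑H, 9α‑H (9β side chain) and 10β‑CH3, and TBS = tert‑butyldimethylsilyl, TES = triethylsilyl.

## Route

Step 1
Reactants: 1 (+)-sclareolide
Product: 2 13,14,15,16-tetranorlabdane-8α,12-diol
Conditions: LiAlH4, THF, 0 °C to rt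
Reagents that add atoms: none
Why: Hydride reduction of the γ‑lactone gives the diol without touching C5, C8, C9 or C10, so the trans‑decalin and the 8α‑O/8β‑CH3 pattern are taken from the chiral pool.

Step 2
Reactants: 2 13,14,15,16-tetranorlabdane-8α,12-diol
Product: 3 12-benzyloxy-13,14,15,16-tetranorlabdan-8α-ol
Conditions: NaH (1.1 equiv), BnBr, n‑Bu4NI (cat.), THF, 0 °C to rt
Reagents that add atoms: benzyl bromide, BrCc1ccccc1
Why: Williamson etherification takes only the primary alkoxide because the tertiary 8α‑OH is too hindered to be alkylated.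

Step 3
Reactants: 3 12-benzyloxy-13,14,15,16-tetranorlabdan-8α-ol
Product: 4 12-benzyloxy-13,14,15,16-tetranorlabd-8(17)-ene
Conditions: SOCl2, pyridine, CH2Cl2, −78 °C
Reagents that add atoms: none
Why: E2 dehydration through the chlorosulfite gives mainly the exocyclic alkene because the equatorial 8α leaving group has anti‑periplanar hydrogens only on C17 (minor Δ7 isomer removed on AgNO3–silica).

Step 4
Reactants: 4 12-benzyloxy-13,14,15,16-tetranorlabd-8(17)-ene
Product: 5 12-benzyloxy-13,14,15,16-tetranorlabd-8(17)-en-7α-ol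
Conditions: SeO2 (0.3 equiv), t‑BuOOH (3 equiv), CH2Cl2, rt
Reagents that add atoms: tert-butyl hydroperoxide, CC(C)(C)OO (oxygen passed on by catalytic selenium dioxide, O=[Se]=O)
Why: Riley allylic hydroxylation (ene reaction then [2,3]‑shift) prefers the allylic CH2 (C7) over the CH (C9) and delivers the oxygen axially on the α‑face.

Step 5
Reactants: 5 12-benzyloxy-13,14,15,16-tetranorlabd-8(17)-en-7α-ol
Product: 6 12-benzyloxy-8α,17-epoxy-13,14,15,16-tetranorlabdan-7α-ol
Conditions: VO(acac)2 (5 mol %), t‑BuOOH, CH2Cl2, rt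
Reagents that add atoms: tert-butyl hydroperoxide, CC(C)(C)OO
Why: Hydroxyl‑directed vanadium epoxidation delivers oxygen syn to the axial 7α‑OH, which is also the face away from the axial C10 methyl, so C8 is set with O α and C17 β.

Step 6
Reactants: 6 12-benzyloxy-8α,17-epoxy-13,14,15,16-tetranorlabdan-7α-ol
Product: 7 12-benzyloxy-13,14,15,16-tetranorlabdane-7α,8α-diol
Conditions: LiAlH4, THF, 0 °C to reflux
Reagents that add atoms: none
Why: SN2 hydride opening at the unhindered CH2 end of the spiro‑epoxide turns C17 into the 8β‑methyl and leaves the C8–O bond intact (8α‑OH).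

Step 7
Reactants: 7 12-benzyloxy-13,14,15,16-tetranorlabdane-7α,8α-diol
Product: 8 12-benzyloxy-8α-hydroxy-13,14,15,16-tetranorlabdan-7-one
Conditions: (COCl)2, DMSO, CH2Cl2, −78 °C; Et3N, to 0 °C
Reagents that add atoms: none
Why: Swern oxidation takes only the secondary alcohol without glycol cleavage, and the quaternary C8 cannot epimerise.

Step 8
Reactants: 8 12-benzyloxy-8α-hydroxy-13,14,15,16-tetranorlabdan-7-one
Product: 9 12-benzyloxy-7,8α-bis(tert-butyldimethylsilyloxy)-13,14,15,16-tetranorlabd-6-ene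
Conditions: TBSOTf (3 equiv), Et3N (6 equiv), CH2Cl2, 0 °C to rt
Reagents that add atoms: tert-butyldimethylsilyl triflate, CC(C)(C)[Si](C)(C)OS(=O)(=O)C(F)(F)F
Why: The silyl triflate caps the tertiary alcohol and, by soft enolisation, forms the silyl enol ether, which is regiodefined because only C6 carries α‑hydrogens.

Step 9
Reactants: 9 12-benzyloxy-7,8α-bis(tert-butyldimethylsilyloxy)-13,14,15,16-tetranorlabd-6-ene
Product: 11 12-benzyloxy-7β,8α-bis(tert-butyldimethylsilyloxy)-13,14,15,16-tetranorlabdan-6α-ol, via 6α-alkylborane 10 (not isolated)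
Conditions: BH3·THF, THF, 0 °C to rt; then 3 M NaOH, 30% H2O2, 0 °C
Reagents that add atoms: hydrogen peroxide, OO
Why: Hydroboration–oxidation of the silyl enol ether puts boron on C6 (β to oxygen) and hydrogen on C7, syn and from the α‑face because three axial methyls (C4β, C8β, C10) block the β‑face; this sets 7β‑OTBS and, after oxidation with retention, a free 6α‑OH.

Step 10
Reactants: 11 12-benzyloxy-7β,8α-bis(tert-butyldimethylsilyloxy)-13,14,15,16-tetranorlabdan-6α-ol
Product: 12 12-benzyloxy-7β,8α-bis(tert-butyldimethylsilyloxy)-13,14,15,16-tetranorlabdan-6-one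
Conditions: Dess–Martin periodinane, NaHCO3, CH2Cl2, rt
Reagents that add atoms: none
Why: Buffered Dess–Martin oxidation removes the wrongly configured C6 carbinol centre without epimerising the equatorial 7β‑silyloxy group or the trans ring fusion.

Step 11
Reactants: 12 12-benzyloxy-7β,8α-bis(tert-butyldimethylsilyloxy)-13,14,15,16-tetranorlabdan-6-one
Product: 13 12-benzyloxy-7β,8α-bis(tert-butyldimethylsilyloxy)-13,14,15,16-tetranorlabdan-6β-ol
Conditions: NaBH4, MeOH–THF, 0 °C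
Reagents that add atoms: none
Why: Borohydride attacks the 6‑ketone from the α‑face because the β‑face is closed by the syn‑axial C4β and C10 methyls, giving the axial 6β‑alcohol.

Step 12
Reactants: 13 12-benzyloxy-7β,8α-bis(tert-butyldimethylsilyloxy)-13,14,15,16-tetranorlabdan-6β-ol
Product: 14 7β,8α-bis(tert-butyldimethylsilyloxy)-13,14,15,16-tetranorlabdane-6β,12-diol
Conditions: H2 (1 atm), 10% Pd/C, EtOAc, rt
Reagents that add atoms: none
Why: Hydrogenolysis removes the benzyl ether at a stage with no alkene present and leaves the silyl ethers alone.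

Step 13
Reactants: 14 7β,8α-bis(tert-butyldimethylsilyloxy)-13,14,15,16-tetranorlabdane-6β,12-diol
Product: 15 6β-hydroxy-7β,8α-bis(tert-butyldimethylsilyloxy)-13,14,15,16-tetranorlabdan-12-al
Conditions: TEMPO (10 mol %), PhI(OAc)2 (1.2 equiv), CH2Cl2, rt
Reagents that add atoms: none
Why: The TEMPO/oxoammonium oxidation is selective for the primary alcohol over the hindered axial 6β‑OH and stops at the aldehyde.

Step 14
Reactants: 16 propanal; 17 cyclohexylamine
Product: 18 N-cyclohexylpropan-1-imine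
Conditions: neat, K2CO3, 0 °C to rt; distil
Reagents that add atoms: none
Why: Simple imine condensation gives the masked propanal that can be metallated without self‑aldolisation.

Step 15
Reactants: 15 6β-hydroxy-7β,8α-bis(tert-butyldimethylsilyloxy)-13,14,15,16-tetranorlabdan-12-al; 18 N-cyclohexylpropan-1-imine
Product: 21 (12E)-6β-hydroxy-7β,8α-bis(tert-butyldimethylsilyloxy)-15-norlabd-12-en-14-al, via lithiated imine 19 (not isolated), via aldol adduct 20 (not isolated)
Conditions: 18 (2.5 equiv), LDA (2.4 equiv), THF, −78 to 0 °C; add 15 at −78 °C, to −20 °C; then aq. oxalic acid, THF, rt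
Reagents that add atoms: water, O
Why: Wittig directed aldol condensation: the aza‑enolate adds to the aldehyde (the first equivalent only deprotonates the 6β‑OH) and acidic hydrolysis with dehydration gives the conjugated 2‑methyl‑2‑enal as the thermodynamically favoured E isomer.

Step 16
Reactants: 21 (12E)-6β-hydroxy-7β,8α-bis(tert-butyldimethylsilyloxy)-15-norlabd-12-en-14-al
Product: 22 (12E)-7β,8α-bis(tert-butyldimethylsilyloxy)labda-12,14-dien-6β-ol
Conditions: Ph3PCH3Br (3 equiv), KOt‑Bu (2.8 equiv), THF, 0 °C to rt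
Reagents that add atoms: methyltriphenylphosphonium bromide, C[P+](c1ccccc1)(c1ccccc1)c1ccccc1.[Br-]
Why: Wittig methylenation of the enal gives the terminal vinyl group without touching the trisubstituted E double bond.

Step 17
Reactants: 22 (12E)-7β,8α-bis(tert-butyldimethylsilyloxy)labda-12,14-dien-6β-ol
Product: 23 (12E)-labda-12,14-diene-6β,7β,8α-triol
Conditions: TBAF (6 equiv), THF, 50 °C
Reagents that add atoms: none
Why: Fluoride desilylation frees both silyl ethers under non‑acidic conditions that cannot protonate the diene or cyclise the 8‑OH onto it.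

Step 18
Reactants: 23 (12E)-labda-12,14-diene-6β,7β,8α-triol
Product: 24 (12E)-6β,8α-dihydroxylabda-12,14-dien-7β-yl acetate
Conditions: Ac2O (1.3 equiv), pyridine, 0 °C to rt
Reagents that add atoms: acetic anhydride, CC(=O)OC(C)=O
Why: Acylation occurs only at the equatorial 7β‑OH because the axial 6β‑OH is shielded by two syn‑axial methyls and the 8α‑OH is tertiary.

## Compound list

1 | (+)-sclareolide (13,14,15,16-tetranorlabdan-12,8α-olide) | O=C1C[C@H]2[C@](C)(O1)CC[C@H]3C(C)(C)CCC[C@@]32C | starting material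
2 | 13,14,15,16-tetranorlabdane-8α,12-diol | OCC[C@H]1[C@](C)(O)CC[C@H]2C(C)(C)CCC[C@@]21C | intermediate
3 | 12-benzyloxy-13,14,15,16-tetranorlabdan-8α-ol | c3ccccc3COCC[C@H]1[C@](C)(O)CC[C@H]2C(C)(C)CCC[C@@]21C | intermediate
4 | 12-benzyloxy-13,14,15,16-tetranorlabd-8(17)-ene | c3ccccc3COCC[C@H]1C(=C)CC[C@H]2C(C)(C)CCC[C@@]21C | intermediate
5 | 12-benzyloxy-13,14,15,16-tetranorlabd-8(17)-en-7α-ol | c3ccccc3COCC[C@H]1C(=C)[C@H](O)C[C@H]2C(C)(C)CCC[C@@]21C | intermediate
6 | 12-benzyloxy-8α,17-epoxy-13,14,15,16-tetranorlabdan-7α-ol | c3ccccc3COCC[C@H]1[C@]4(OC4)[C@H](O)C[C@H]2C(C)(C)CCC[C@@]21C | intermediate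
7 | 12-benzyloxy-13,14,15,16-tetranorlabdane-7α,8α-diol | c3ccccc3COCC[C@H]1[C@](C)(O)[C@H](O)C[C@H]2C(C)(C)CCC[C@@]21C | intermediate
8 | 12-benzyloxy-8α-hydroxy-13,14,15,16-tetranorlabdan-7-one | c3ccccc3COCC[C@H]1[C@](C)(O)C(=O)C[C@H]2C(C)(C)CCC[C@@]21C | intermediate
9 | 12-benzyloxy-7,8α-bis(TBS-oxy)-13,14,15,16-tetranorlabd-6-ene | c3ccccc3COCC[C@H]1[C@](C)(O[Si](C)(C)C(C)(C)C)C(O[Si](C)(C)C(C)(C)C)=C[C@H]2C(C)(C)CCC[C@@]21C | intermediate
10 | 6α-alkylborane: 12-benzyloxy-6α-boranyl-7β,8α-bis(TBS-oxy)-13,14,15,16-tetranorlabdane (not isolated) | c3ccccc3COCC[C@H]1[C@](C)(O[Si](C)(C)C(C)(C)C)[C@@H](O[Si](C)(C)C(C)(C)C)[C@H](B)[C@H]2C(C)(C)CCC[C@@]21C | intermediate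
11 | 12-benzyloxy-7β,8α-bis(TBS-oxy)-13,14,15,16-tetranorlabdan-6α-ol | c3ccccc3COCC[C@H]1[C@](C)(O[Si](C)(C)C(C)(C)C)[C@@H](O[Si](C)(C)C(C)(C)C)[C@H](O)[C@H]2C(C)(C)CCC[C@@]21C | intermediate
12 | 12-benzyloxy-7β,8α-bis(TBS-oxy)-13,14,15,16-tetranorlabdan-6-one | c3ccccc3COCC[C@H]1[C@](C)(O[Si](C)(C)C(C)(C)C)[C@@H](O[Si](C)(C)C(C)(C)C)C(=O)[C@H]2C(C)(C)CCC[C@@]21C | intermediate
13 | 12-benzyloxy-7β,8α-bis(TBS-oxy)-13,14,15,16-tetranorlabdan-6β-ol | c3ccccc3COCC[C@H]1[C@](C)(O[Si](C)(C)C(C)(C)C)[C@@H](O[Si](C)(C)C(C)(C)C)[C@@H](O)[C@H]2C(C)(C)CCC[C@@]21C | intermediate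
14 | 7β,8α-bis(TBS-oxy)-13,14,15,16-tetranorlabdane-6β,12-diol | OCC[C@H]1[C@](C)(O[Si](C)(C)C(C)(C)C)[C@@H](O[Si](C)(C)C(C)(C)C)[C@@H](O)[C@H]2C(C)(C)CCC[C@@]21C | intermediate
15 | 6β-hydroxy-7β,8α-bis(TBS-oxy)-13,14,15,16-tetranorlabdan-12-al | O=CC[C@H]1[C@](C)(O[Si](C)(C)C(C)(C)C)[C@@H](O[Si](C)(C)C(C)(C)C)[C@@H](O)[C@H]2C(C)(C)CCC[C@@]21C | intermediate
16 | propanal | CCC=O | starting material
17 | cyclohexylamine | NC1CCCCC1 | starting material
18 | N-cyclohexylpropan-1-imine | CC/C=N/C1CCCCC1 | intermediate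
19 | lithiated imine: lithium N-cyclohexyl-N-(prop-1-enyl)amide (not isolated) | CC=CN([Li])C1CCCCC1 | intermediate
20 | aldol adduct: 12-hydroxy-14-(cyclohexylimino) compound, C12/C13 diastereomer mixture, shown protonated (not isolated) | CC(C=NC3CCCCC3)C(O)C[C@H]1[C@](C)(O[Si](C)(C)C(C)(C)C)[C@@H](O[Si](C)(C)C(C)(C)C)[C@@H](O)[C@H]2C(C)(C)CCC[C@@]21C | intermediate
21 | (12E)-6β-hydroxy-7β,8α-bis(TBS-oxy)-15-norlabd-12-en-14-al | O=C/C(C)=C/C[C@H]1[C@](C)(O[Si](C)(C)C(C)(C)C)[C@@H](O[Si](C)(C)C(C)(C)C)[C@@H](O)[C@H]2C(C)(C)CCC[C@@]21C | intermediate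
22 | (12E)-7β,8α-bis(TBS-oxy)labda-12,14-dien-6β-ol | C=C/C(C)=C/C[C@H]1[C@](C)(O[Si](C)(C)C(C)(C)C)[C@@H](O[Si](C)(C)C(C)(C)C)[C@@H](O)[C@H]2C(C)(C)CCC[C@@]21C | intermediate
23 | (12E)-labda-12,14-diene-6β,7β,8α-triol | C=C/C(C)=C/C[C@H]1[C@](C)(O)[C@@H](O)[C@@H](O)[C@H]2C(C)(C)CCC[C@@]21C | intermediate
24 | (12E)-6β,8α-dihydroxylabda-12,14-dien-7β-yl acetate (CNP0225877.1) | C=C/C(C)=C/C[C@H]1[C@](C)(O)[C@@H](OC(C)=O)[C@@H](O)[C@H]2C(C)(C)CCC[C@@]21C | target

## Step count and risks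

Total step count: 18. Longest linear sequence: 17 (steps 1–13 and 15–18).

The three steps most likely to fail:

Step 4 (SeO2 allylic hydroxylation; over‑oxidation to the enone or attack at C9 can lower the yield). The fallback sets out from 4 and comes back at 5. Lemieux–Johnson cleavage of the exocyclic alkene (cat. OsO4, NaIO4, 2,6‑lutidine, dioxane–water) gives 12-benzyloxy-13,14,15,16,17-pentanorlabdan-8-one F1. Kinetic enolisation at the C7 methylene (LDA, TMSCl, THF, −78 °C) gives 12-benzyloxy-8-(trimethylsilyloxy)-13,14,15,16,17-pentanorlabd-7-ene F2. Rubottom oxidation (mCPBA, NaHCO3, CH2Cl2, 0 °C, then citric acid in MeOH) adds oxygen axially from the α‑face and gives 12-benzyloxy-7α-hydroxy-13,14,15,16,17-pentanorlabdan-8-one F3. Wittig methylenation with excess Ph3P=CH2 (THF, reflux) puts C17 back and returns to 5.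

Step 9 (hydroboration of a hindered silyl enol ether; slow addition, or silyl migration during the basic oxidation, would spoil the 6‑OH/7‑OTBS differentiation). The fallback sets out from 9 and comes back at 11. Rubottom oxidation of 9 (mCPBA, NaHCO3, CH2Cl2, −20 °C, then HF·pyridine) from the α‑face gives 12-benzyloxy-6α-hydroxy-8α-(TBS-oxy)-13,14,15,16-tetranorlabdan-7-one F4. TESCl and imidazole in DMF give 12-benzyloxy-8α-(TBS-oxy)-6α-(TES-oxy)-13,14,15,16-tetranorlabdan-7-one F5. NaBH4 in MeOH reduces from the α‑face to 12-benzyloxy-8α-(TBS-oxy)-6α-(TES-oxy)-13,14,15,16-tetranorlabdan-7β-ol F6. TBSOTf and 2,6‑lutidine give 12-benzyloxy-7β,8α-bis(TBS-oxy)-6α-(TES-oxy)-13,14,15,16-tetranorlabdane F7. PPTS in MeOH at 0 °C removes only the triethylsilyl group and returns to 11.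

Step 15 (directed aldol on an enolisable aldehyde with a free hydroxyl; proton transfer, incomplete dehydration or TBS loss in the acidic hydrolysis are the risks). The fallback sets out from 15 and comes back at 21. Wittig olefination with ethyl 2-(triphenylphosphoranylidene)propanoate (toluene, 80 °C) gives ethyl (12E)-6β-hydroxy-7β,8α-bis(TBS-oxy)-15-norlabd-12-en-14-oate F8. DIBAL‑H (CH2Cl2, −78 °C) gives (12E)-7β,8α-bis(TBS-oxy)-15-norlabd-12-ene-6β,14-diol F9. MnO2 (CH2Cl2, rt) oxidises only the allylic alcohol and returns to 21.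

## Further compounds

F1 | step 4 | 12-benzyloxy-13,14,15,16,17-pentanorlabdan-8-one | c3ccccc3COCC[C@H]1C(=O)CC[C@H]2C(C)(C)CCC[C@@]21C
F2 | step 4 | 12-benzyloxy-8-(trimethylsilyloxy)-13,14,15,16,17-pentanorlabd-7-ene | c3ccccc3COCC[C@H]1C(O[Si](C)(C)C)=CC[C@H]2C(C)(C)CCC[C@@]21C
F3 | step 4 | 12-benzyloxy-7α-hydroxy-13,14,15,16,17-pentanorlabdan-8-one | c3ccccc3COCC[C@H]1C(=O)[C@H](O)C[C@H]2C(C)(C)CCC[C@@]21C
F4 | step 9 | 12-benzyloxy-6α-hydroxy-8α-(TBS-oxy)-13,14,15,16-tetranorlabdan-7-one | c3ccccc3COCC[C@H]1[C@](C)(O[Si](C)(C)C(C)(C)C)C(=O)[C@H](O)[C@H]2C(C)(C)CCC[C@@]21C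
F5 | step 9 | 12-benzyloxy-8α-(TBS-oxy)-6α-(TES-oxy)-13,14,15,16-tetranorlabdan-7-one | c3ccccc3COCC[C@H]1[C@](C)(O[Si](C)(C)C(C)(C)C)C(=O)[C@H](O[Si](CC)(CC)CC)[C@H]2C(C)(C)CCC[C@@]21C
F6 | step 9 | 12-benzyloxy-8α-(TBS-oxy)-6α-(TES-oxy)-13,14,15,16-tetranorlabdan-7β-ol | c3ccccc3COCC[C@H]1[C@](C)(O[Si](C)(C)C(C)(C)C)[C@@H](O)[C@H](O[Si](CC)(CC)CC)[C@H]2C(C)(C)CCC[C@@]21C
F7 | step 9 | 12-benzyloxy-7β,8α-bis(TBS-oxy)-6α-(TES-oxy)-13,14,15,16-tetranorlabdane | c3ccccc3COCC[C@H]1[C@](C)(O[Si](C)(C)C(C)(C)C)[C@@H](O[Si](C)(C)C(C)(C)C)[C@H](O[Si](CC)(CC)CC)[C@H]2C(C)(C)CCC[C@@]21C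
F8 | step 15 | ethyl (12E)-6β-hydroxy-7β,8α-bis(TBS-oxy)-15-norlabd-12-en-14-oate | CCOC(=O)/C(C)=C/C[C@H]1[C@](C)(O[Si](C)(C)C(C)(C)C)[C@@H](O[Si](C)(C)C(C)(C)C)[C@@H](O)[C@H]2C(C)(C)CCC[C@@]21C
F9 | step 15 | (12E)-7β,8α-bis(TBS-oxy)-15-norlabd-12-ene-6β,14-diol | OC/C(C)=C/C[C@H]1[C@](C)(O[Si](C)(C)C(C)(C)C)[C@@H](O[Si](C)(C)C(C)(C)C)[C@@H](O)[C@H]2C(C)(C)CCC[C@@]21C
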